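**Strategy.** The oxolane ring is opened at C2–C3. C2 is a benzylic CH bonded to the ring oxygen O1, and in the open chain C3–C4(=O)–C5H2–O1–C2H2Ar it is the fifth atom counted from C3, so a dirhodium carbene generated at C3 can insert into a C2–H bond. This one operation closes the oxolane, forms C2–C3, sets C2 under catalyst control and leaves C3, which epimerises through its enol, in the more stable trans arrangement. The substrate is an acyclic α-diazo β-keto ester carrying a veratryl ether, made in two steps. The C4 ketone is then used to build the quaternary acetoxy/benzyl centre by methylenation, epoxidation and aryl Grignard opening.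

Key step: step 3

Remark: which enantiomer of the catalyst delivers (2S)-5 cannot be read from the substrate; it is fixed in a first run, and the route is written for that enantiomer. Unless a name says otherwise, ring atoms carry the numbering of the target (O1, C2 aryl, C3 arm, C4, C5).

**Step 1**
Reactants: 1 (3,4-dimethoxyphenyl)methanol; 2 methyl 4-chloro-3-oxobutanoate
Product: 3 methyl 4-[(3,4-dimethoxybenzyl)oxy]-3-oxobutanoate
Conditions: NaH (2.2 equiv), THF, 0 °C → rt
Reagents that add atoms: none
Why: Williamson ether synthesis in which one equivalent of hydride turns 2 into its enolate, shielding both carbonyl groups, while the sodium alkoxide of 1 displaces the primary chloride by SN2.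

**Step 2**
Reactants: 3 methyl 4-[(3,4-dimethoxybenzyl)oxy]-3-oxobutanoate
Product: 4 methyl 2-diazo-4-[(3,4-dimethoxybenzyl)oxy]-3-oxobutanoate
Conditions: p-ABSA, Et3N, MeCN, 0 °C → rt
Reagents that add atoms: 4-acetamidobenzenesulfonyl azide (p-ABSA), CC(=O)Nc1ccc(cc1)S(=O)(=O)N=[N+]=[N-]
Why: Regitz diazo transfer, in which the amine-generated enolate of the doubly activated methylene attacks the terminal azide nitrogen and the adduct collapses to the diazo compound and the sulfonamide.

**Step 3**
Reactants: 4 methyl 2-diazo-4-[(3,4-dimethoxybenzyl)oxy]-3-oxobutanoate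
Product: 5 methyl (2S,3R)-2-(3,4-dimethoxyphenyl)-4-oxooxolane-3-carboxylate (2,3-trans)
Conditions: Rh2(PTTL)4 (dirhodium tetrakis[N-phthaloyl-tert-leucinate], 2 mol %, using the enantiomer that gives (2S)-5), CH2Cl2, 0 °C, slow addition of 4
Reagents that add atoms: none
Why: Loss of N2 from 4 at the divalent rhodium centre gives an electrophilic keto-ester carbene at C3, which inserts into a benzylic C2–H bond through a concerted but asynchronous three-centre transition state with hydride-transfer character; this is the established dirhodium-catalysed intramolecular C–H insertion of α-diazo β-keto esters next to an ether oxygen (reaction type: carbene 1,5-C–H insertion). The oxolan-3-one ring is closed in the 1,5-insertion mode, the carbene carbon bonding to the fifth chain atom, which is the normal five-ring preference of such carbenes. C2 is set by the chiral carboxylate ligands, which let only one of the two enantiotopic benzylic hydrogens reach the carbene; C3 lies between two carbonyl groups, equilibrates through its enol and should rest trans to the aryl group, giving (2S,3R). The step needs site selectivity for C2–H over oxonium ylide formation, attack on the arene and carbene dimerisation: the C2–H bonds are the only ones a five-membered closure can reach and are activated by both O1 and the electron-rich ring, attack of O1 on the carbene would need a four-membered ring, and slow addition of 4 keeps the diazo concentration low.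

**Step 4**
Reactants: 5 methyl (2S,3R)-2-(3,4-dimethoxyphenyl)-4-oxooxolane-3-carboxylate
Product: 7 (2S,3S)-2-(3,4-dimethoxyphenyl)-3-(hydroxymethyl)oxolan-4-ol as a mixture of C4 epimers, via hydroxy ester 6 (not isolated)
Conditions: LiBH4 (3 equiv), MeOH (1 equiv), THF, 0 °C → rt
Reagents that add atoms: none
Why: Borohydride reduction in which the ketone is reduced first and the ester then follows with help from the neighbouring alkoxyborate; the C4 carbinol centre forms unselectively, which is harmless because step 6 removes it, and the 2,3-trans relationship is carried over (the 3S label is only a change in CIP ranking).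

**Step 5**
Reactants: 7 (2S,3S)-2-(3,4-dimethoxyphenyl)-3-(hydroxymethyl)oxolan-4-ol
Product: 8 (2S,3S)-3-[(tert-butyldimethylsilyloxy)methyl]-2-(3,4-dimethoxyphenyl)oxolan-4-ol as a mixture of C4 epimers
Conditions: TBSCl (1.05 equiv), imidazole, CH2Cl2, 0 °C
Reagents that add atoms: tert-butyldimethylsilyl chloride (TBSCl), CC(C)(C)[Si](C)(C)Cl
Why: Selective silylation, since the bulky silyl chloride should react with the primary hydroxyl much faster than with the secondary ring hydroxyl.

**Step 6**
Reactants: 8 (2S,3S)-3-[(tert-butyldimethylsilyloxy)methyl]-2-(3,4-dimethoxyphenyl)oxolan-4-ol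
Product: 9 (2S,3R)-3-[(tert-butyldimethylsilyloxy)methyl]-2-(3,4-dimethoxyphenyl)oxolan-4-one
Conditions: DMP, CH2Cl2, 0 °C → rt
Reagents that add atoms: none
Why: Dess–Martin oxidation of the secondary alcohol under base-free conditions should converge both C4 epimers on one ketone without enolising C3 or touching the silyl and benzylic ethers.

**Step 7**
Reactants: 9 (2S,3R)-3-[(tert-butyldimethylsilyloxy)methyl]-2-(3,4-dimethoxyphenyl)oxolan-4-one
Product: 10 tert-butyl{[(2S,3R)-2-(3,4-dimethoxyphenyl)-4-methylideneoxolan-3-yl]methoxy}dimethylsilane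
Conditions: Cp2TiMe2 (3 equiv), toluene/THF, 65 °C, dark
Reagents that add atoms: dimethyltitanocene (Cp2TiMe2), C[Ti](C)(C1C=CC=C1)C1C=CC=C1
Why: Petasis methylenation, in which thermally formed Cp2Ti=CH2 olefinates the ketone through an oxatitanacyclobutane; it is chosen over a basic ylide because an enolate at C3 could expel the silyloxy group or the ring oxygen O1.

**Step 8**
Reactants: 10 tert-butyl{[(2S,3R)-2-(3,4-dimethoxyphenyl)-4-methylideneoxolan-3-yl]methoxy}dimethylsilane
Product: 11 C4 spiro-epoxide of 10, tert-butyl{[(3R,6S,7R)-6-(3,4-dimethoxyphenyl)-1,5-dioxaspiro[2.4]heptan-7-yl]methoxy}dimethylsilane (spiro numbering; epoxide oxygen cis to the C2 aryl group, epoxide CH2 cis to the C3 arm)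
Conditions: mCPBA, CH2Cl2, 0 °C
Reagents that add atoms: 3-chloroperbenzoic acid (mCPBA), OOC(=O)c1cccc(Cl)c1
Why: Prilezhaev epoxidation of the 1,1-disubstituted exocyclic alkene, in which the peracid should approach C4 from the face opposite the adjacent C3 silyloxymethyl arm, placing the oxygen trans and the epoxide CH2 cis to that arm, as the target requires.

**Step 9**
Reactants: 12 4-bromo-2-methoxyphenol
Product: 13 (4-bromo-2-methoxyphenoxy)(tert-butyl)dimethylsilane
Conditions: TBSCl, imidazole, DMF, rt
Reagents that add atoms: tert-butyldimethylsilyl chloride (TBSCl), CC(C)(C)[Si](C)(C)Cl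
Why: Standard phenol silylation, giving an aryl silyl ether that tolerates Grignard formation and is removed together with the primary silyl ether in the last step.

**Step 10**
Reactants: 11 C4 spiro-epoxide; 13 (4-bromo-2-methoxyphenoxy)(tert-butyl)dimethylsilane
Product: 15 (2S,3R,4S)-4-[4-(tert-butyldimethylsilyloxy)-3-methoxybenzyl]-3-[(tert-butyldimethylsilyloxy)methyl]-2-(3,4-dimethoxyphenyl)oxolan-4-ol, via arylmagnesium bromide 14 (not isolated)
Conditions: 13, Mg, THF, 50 °C; then CuI (10 mol %), 11, THF, −30 → 0 °C
Reagents that add atoms: none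
Why: Copper-catalysed Grignard opening of an epoxide, in which the aryl group attacks the unsubstituted epoxide carbon by SN2, so the C4–O bond and the configuration set in step 8 are kept and the new benzyl group is cis to the C3 arm (the C4 label changes from R to S only through CIP ranking).

**Step 11**
Reactants: 15 (2S,3R,4S)-4-[4-(tert-butyldimethylsilyloxy)-3-methoxybenzyl]-3-[(tert-butyldimethylsilyloxy)methyl]-2-(3,4-dimethoxyphenyl)oxolan-4-ol
Product: 16 (2S,3R,4S)-4-[4-(tert-butyldimethylsilyloxy)-3-methoxybenzyl]-3-[(tert-butyldimethylsilyloxy)methyl]-2-(3,4-dimethoxyphenyl)oxolan-4-yl acetate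
Conditions: Ac2O, DMAP, Et3N, CH2Cl2, rt → 40 °C
Reagents that add atoms: acetic anhydride, CC(=O)OC(C)=O
Why: Steglich-type DMAP-catalysed acylation, in which the N-acetylpyridinium ion acetylates the only free hydroxyl, the tertiary one, with no bond to C4 being broken.

**Step 12**
Reactants: 16 (2S,3R,4S)-4-[4-(tert-butyldimethylsilyloxy)-3-methoxybenzyl]-3-[(tert-butyldimethylsilyloxy)methyl]-2-(3,4-dimethoxyphenyl)oxolan-4-yl acetate
Product: 17 (2S,3R,4S)-2-(3,4-dimethoxyphenyl)-4-(4-hydroxy-3-methoxybenzyl)-3-(hydroxymethyl)oxolan-4-yl acetate (CNP0310348.1)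
Conditions: TBAF, AcOH (1 equiv per fluoride), THF, 0 °C → rt
Reagents that add atoms: none
Why: Fluoride-mediated desilylation, in which buffered fluoride cleaves the aryl and the primary alkyl silyl ether through pentacoordinate silicates while the acetic acid keeps the freed primary hydroxyl protonated, so the tertiary acetate should neither migrate nor be cleaved.

**Compound list**
1 | (3,4-dimethoxyphenyl)methanol | COc1ccc(CO)cc1OC | starting material
2 | methyl 4-chloro-3-oxobutanoate | COC(=O)CC(=O)CCl | starting material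
3 | methyl 4-[(3,4-dimethoxybenzyl)oxy]-3-oxobutanoate | COC(=O)CC(=O)COCc1ccc(OC)c(OC)c1 | intermediate
4 | methyl 2-diazo-4-[(3,4-dimethoxybenzyl)oxy]-3-oxobutanoate | COC(=O)C(=[N+]=[N-])C(=O)COCc1ccc(OC)c(OC)c1 | intermediate
5 | methyl (2S,3R)-2-(3,4-dimethoxyphenyl)-4-oxooxolane-3-carboxylate | O=C1CO[C@H](c2ccc(OC)c(OC)c2)[C@H]1C(=O)OC | intermediate
6 | methyl (2S,3S)-2-(3,4-dimethoxyphenyl)-4-hydroxyoxolane-3-carboxylate (2,3-trans, both C4 epimers) | OC1CO[C@H](c2ccc(OC)c(OC)c2)[C@H]1C(=O)OC | intermediate (not isolated)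
7 | (2S,3S)-2-(3,4-dimethoxyphenyl)-3-(hydroxymethyl)oxolan-4-ol (2,3-trans, both C4 epimers) | OC1CO[C@H](c2ccc(OC)c(OC)c2)[C@H]1CO | intermediate
8 | (2S,3S)-3-[(tert-butyldimethylsilyloxy)methyl]-2-(3,4-dimethoxyphenyl)oxolan-4-ol (2,3-trans, both C4 epimers) | OC1CO[C@H](c2ccc(OC)c(OC)c2)[C@H]1CO[Si](C)(C)C(C)(C)C | intermediate
9 | (2S,3R)-3-[(tert-butyldimethylsilyloxy)methyl]-2-(3,4-dimethoxyphenyl)oxolan-4-one | O=C1CO[C@H](c2ccc(OC)c(OC)c2)[C@H]1CO[Si](C)(C)C(C)(C)C | intermediate
10 | tert-butyl{[(2S,3R)-2-(3,4-dimethoxyphenyl)-4-methylideneoxolan-3-yl]methoxy}dimethylsilane | C=C1CO[C@H](c2ccc(OC)c(OC)c2)[C@H]1CO[Si](C)(C)C(C)(C)C | intermediate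
11 | tert-butyl{[(3R,6S,7R)-6-(3,4-dimethoxyphenyl)-1,5-dioxaspiro[2.4]heptan-7-yl]methoxy}dimethylsilane (epoxide O cis to aryl) | C1O[C@@]12CO[C@H](c3ccc(OC)c(OC)c3)[C@H]2CO[Si](C)(C)C(C)(C)C | intermediate
12 | 4-bromo-2-methoxyphenol | COc1cc(Br)ccc1O | starting material
13 | (4-bromo-2-methoxyphenoxy)(tert-butyl)dimethylsilane | COc1cc(Br)ccc1O[Si](C)(C)C(C)(C)C | intermediate
14 | [4-(tert-butyldimethylsilyloxy)-3-methoxyphenyl]magnesium bromide | COc1cc([Mg]Br)ccc1O[Si](C)(C)C(C)(C)C | intermediate (not isolated)
15 | (2S,3R,4S)-4-[4-(tert-butyldimethylsilyloxy)-3-methoxybenzyl]-3-[(tert-butyldimethylsilyloxy)methyl]-2-(3,4-dimethoxyphenyl)oxolan-4-ol | COc1cc(C[C@@]2(O)CO[C@H](c3ccc(OC)c(OC)c3)[C@H]2CO[Si](C)(C)C(C)(C)C)ccc1O[Si](C)(C)C(C)(C)C | intermediate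
16 | (2S,3R,4S)-4-[4-(tert-butyldimethylsilyloxy)-3-methoxybenzyl]-3-[(tert-butyldimethylsilyloxy)methyl]-2-(3,4-dimethoxyphenyl)oxolan-4-yl acetate | COc1cc(C[C@@]2(OC(C)=O)CO[C@H](c3ccc(OC)c(OC)c3)[C@H]2CO[Si](C)(C)C(C)(C)C)ccc1O[Si](C)(C)C(C)(C)C | intermediate
17 | (2S,3R,4S)-2-(3,4-dimethoxyphenyl)-4-(4-hydroxy-3-methoxybenzyl)-3-(hydroxymethyl)oxolan-4-yl acetate | COc1cc(C[C@@]2(OC(C)=O)CO[C@H](c3ccc(OC)c(OC)c3)[C@H]2CO)ccc1O | target

**Step count.** Total: 12 steps. Longest linear sequence: 11 steps (steps 1–8 and 10–12); step 9 is a one-step side branch.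

**Steps most likely to fail**

1. Step 3. The chiral carboxylate may discriminate the two enantiotopic benzylic hydrogens only partly, so that 5 forms with insufficient enantiomeric purity. Fallback, setting out from 4 and returning at 7: achiral Rh2(OAc)4 in CH2Cl2 should give the racemic trans keto ester F1. DMAP-catalysed transesterification of F1 with (1R,2S,5R)-menthol in refluxing toluene converts the enantiomers into two diastereomeric menthyl esters. The (2S,3R) menthyl ester F2 is separated by crystallisation or chromatography from its (2R,3S) diastereomer F3, which is discarded. LiBH4 reduction of F2 releases menthol and delivers diol 7.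

2. Step 8. Facial selectivity may be poor, because the peracid meets the C3 arm on one face of the alkene and the C2 aryl group, one carbon further away, on the other. Fallback, setting out from 10 and returning at 11: dihydroxylation with OsO4 and NMO, if needed with the matched Sharpless ligand, passes through a bulkier transition state that should respond more strongly to the adjacent arm, and gives the diol F4 with the tertiary hydroxyl cis to the aryl group. Tosylation of the primary hydroxyl (TsCl, Et3N, catalytic Bu2SnO) gives the monotosylate F5. K2CO3 in MeOH closes the epoxide by attack of the tertiary alkoxide, with no change at C4, giving 11.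

3. Step 12. The freed primary hydroxyl sits 1,3 to the tertiary acetate, so acetyl migration to the primary oxygen or loss of the acetate may accompany fluoride treatment. Fallback, setting out from 15 and returning at 17: unbuffered TBAF removes both silyl groups before any acetate is present, giving the triol F6. Exhaustive acetylation (Ac2O, DMAP, Et3N) gives the triacetate F7. Lipase B from Candida antarctica with n-butanol in MTBE then transesterifies only the primary and the phenolic acetate under neutral conditions, since a tertiary acetate is not accepted by the enzyme, giving 17.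

**Further compounds**
F1 | step 3 | racemic methyl trans-2-(3,4-dimethoxyphenyl)-4-oxooxolane-3-carboxylate (both enantiomers) | O=C1CO[C@H](c2ccc(OC)c(OC)c2)[C@H]1C(=O)OC.O=C1CO[C@@H](c2ccc(OC)c(OC)c2)[C@@H]1C(=O)OC
F2 | step 3 | (1R,2S,5R)-menthyl (2S,3R)-2-(3,4-dimethoxyphenyl)-4-oxooxolane-3-carboxylate | O=C1CO[C@H](c2ccc(OC)c(OC)c2)[C@H]1C(=O)O[C@@H]1C[C@H](C)CC[C@H]1C(C)C
F3 | step 3 | (1R,2S,5R)-menthyl (2R,3S)-2-(3,4-dimethoxyphenyl)-4-oxooxolane-3-carboxylate | O=C1CO[C@@H](c2ccc(OC)c(OC)c2)[C@@H]1C(=O)O[C@@H]1C[C@H](C)CC[C@H]1C(C)C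
F4 | step 8 | 3-[(tert-butyldimethylsilyloxy)methyl]-2-(3,4-dimethoxyphenyl)-4-(hydroxymethyl)oxolan-4-ol, tertiary OH cis to aryl, 2,3-trans, 2S | OC[C@@]1(O)CO[C@H](c2ccc(OC)c(OC)c2)[C@H]1CO[Si](C)(C)C(C)(C)C
F5 | step 8 | primary 4-methylbenzenesulfonate of F4 | Cc1ccc(cc1)S(=O)(=O)OC[C@@]1(O)CO[C@H](c2ccc(OC)c(OC)c2)[C@H]1CO[Si](C)(C)C(C)(C)C
F6 | step 12 | (2S,3R,4S)-2-(3,4-dimethoxyphenyl)-4-(4-hydroxy-3-methoxybenzyl)-3-(hydroxymethyl)oxolan-4-ol | COc1cc(C[C@@]2(O)CO[C@H](c3ccc(OC)c(OC)c3)[C@H]2CO)ccc1O
F7 | step 12 | triacetate of F6 (tertiary, primary and phenolic acetates) | COc1cc(C[C@@]2(OC(C)=O)CO[C@H](c3ccc(OC)c(OC)c3)[C@H]2COC(C)=O)ccc1OC(C)=O
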